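**Retrosynthetic overview**
1. 14 ⇐ 13: the C4 aldehyde is oxidised to the acid last; the acetate is already in place.
2. 13 ⇐ 11 + 12: ring A is closed last by a catalyst-controlled [4+2] (bonds C2–C3 and C4–C5), which sets C4 and C5 and leaves the C1=C10 alkene.
3. 11 ⇐ 9 ⇐ 7 ⇐ 6: the semicyclic diene comes from the ring B ketone by enol triflation and vinylation; the allylic acetate comes from the enoate.
4. 6 ⇐ 4 + 5: the E-trisubstituted side-chain alkene comes from olefination of the methyl ketone.
5. 4 ⇐ 1 + 2: ring B is bought as achiral enone 1; C8 and C9 are set in one organocatalytic reductive Michael step (first stereocentres).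

Assumption and convention: atoms are labelled by halimane numbering (ring A = C1–C5, C10; ring B = C5–C10; C4 bears CH3/CO2H, C9 bears CH3 and the C11–C15 chain; target = 4S,5R,8S,9R, 13E), and where a chiral catalyst is named its antipode is the one that gives the facial sense stated in that step.

**Step 1**
Reactants: 1 2,3-dimethylcyclohex-2-en-1-one; 2 methyl vinyl ketone
Product: 4 (2R,3S)-2,3-dimethyl-2-(3-oxobutyl)cyclohexan-1-one, via saturated ketone 3 (not isolated)
Conditions: tert-butyl valinate·TRIP salt (15 mol%, antipode giving hydride delivery to the C3 Re face), diethyl 2,6-dimethyl-1,4-dihydropyridine-3,5-dicarboxylate (Hantzsch ester, 1.1 equiv), Bu2O, 60 °C; once the Hantzsch ester is consumed, 2 (2.5 equiv, slow addition), 40 °C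
Reagents that add atoms: 2 methyl vinyl ketone (CC(=O)C=C)
Why: Proposed new method: a one-flask iminium-reduction/enamine-Michael relay in which the primary ammonium phosphate condenses with 1 to an iminium ion, the Hantzsch ester transfers hydride to the C3 Re face inside the chiral ion pair to set the (3S) methyl centre (C8), and the resulting more-substituted secondary enamine (in equilibrium with 3 and its imine) adds to 2 through a six-membered aza-ene-type transition state anti to the pseudoaxial C3 methyl, creating the quaternary C2 (C9) with the two methyls cis before hydrolysis releases 4 and the amine; the closest known reactions are the amine-salt/Hantzsch-ester transfer hydrogenation of 3-substituted cyclohexenones, the intramolecular organocatalytic reductive Michael cyclisation, and the chiral-imine or phosphoric-acid (enol) Michael addition of 2-substituted cyclohexanones to enones.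

**Step 2**
Reactants: 4 (2R,3S)-2,3-dimethyl-2-(3-oxobutyl)cyclohexan-1-one; 5 ethyl 2-[di(propan-2-yloxy)phosphoryl]acetate
Product: 6 ethyl (2E)-5-[(1R,2S)-1,2-dimethyl-6-oxocyclohexyl]-3-methylpent-2-enoate
Conditions: 5 (1.5 equiv), NaH (1.4 equiv), THF, 0 °C; then 4, 0 to 40 °C; chromatography removes the minor Z isomer
Reagents that add atoms: 5 ethyl 2-[di(propan-2-yloxy)phosphoryl]acetate (CCOC(=O)CP(=O)(OC(C)C)OC(C)C)
Why: Horner–Wadsworth–Emmons olefination in which the preformed phosphonate anion attacks only the unhindered methyl ketone (the ring carbonyl is flanked by the quaternary centre) and the bulky diisopropyl phosphonate favours the E-enoate (about 9:1 expected), with no stereocentre touched.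

**Step 3**
Reactants: 6 ethyl (2E)-5-[(1R,2S)-1,2-dimethyl-6-oxocyclohexyl]-3-methylpent-2-enoate
Product: 7 ethyl (2E)-5-[(1R,6S)-1,6-dimethyl-2-{[(trifluoromethyl)sulfonyl]oxy}cyclohex-2-en-1-yl]-3-methylpent-2-enoate
Conditions: Tf2O (1.3 equiv), 2,6-di-tert-butyl-4-methylpyridine (1.5 equiv), CH2Cl2, 0 °C to rt
Reagents that add atoms: trifluoromethanesulfonic anhydride, Tf2O (O=S(=O)(OS(=O)(=O)C(F)(F)F)C(F)(F)F)
Why: Electrophilic enol triflation under non-basic conditions gives a single regioisomer because the ketone can enolise only towards C5 (C9 is quaternary), and the enoate, which a strong amide base would deprotonate, is left alone.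

**Step 4**
Reactants: 7 enol triflate (name as above); 8 tributyl(ethenyl)stannane
Product: 9 ethyl (2E)-5-[(1R,6S)-2-ethenyl-1,6-dimethylcyclohex-2-en-1-yl]-3-methylpent-2-enoate
Conditions: Pd(PPh3)4 (5 mol%), LiCl (3 equiv), 8 (1.3 equiv), THF, 65 °C
Reagents that add atoms: 8 tributyl(ethenyl)stannane (CCCC[Sn](CCCC)(CCCC)C=C)
Why: Stille cross-coupling (oxidative addition of the enol triflate to zerovalent palladium assisted by chloride, transmetalation from tin, reductive elimination) installs C1–C2 as a vinyl group without touching the stereocentres or the enoate.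

**Step 5**
Reactants: 9 ethyl (2E)-5-[(1R,6S)-2-ethenyl-1,6-dimethylcyclohex-2-en-1-yl]-3-methylpent-2-enoate
Product: 11 (2E)-5-[(1R,6S)-2-ethenyl-1,6-dimethylcyclohex-2-en-1-yl]-3-methylpent-2-en-1-yl acetate, via allylic alcohol 10 (not isolated)
Conditions: i-Bu2AlH (2.2 equiv), CH2Cl2, −78 to 0 °C; then pyridine, DMAP (cat.), Ac2O (5 equiv), 0 °C to rt; aqueous potassium sodium tartrate work-up
Reagents that add atoms: acetic anhydride (CC(=O)OC(C)=O)
Why: 1,2-Reduction of the enoate by i-Bu2AlH gives the aluminium alkoxide of 10, which is acetylated in the same flask by DMAP-catalysed acylation, while the diene, the E-alkene and both stereocentres are inert to hydride and to Ac2O.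

**Step 6**
Reactants: 11 (2E)-5-[(1R,6S)-2-ethenyl-1,6-dimethylcyclohex-2-en-1-yl]-3-methylpent-2-en-1-yl acetate; 12 methacrolein
Product: 13 (1S,5R,6S,8aR)-5-[(3E)-5-(acetyloxy)-3-methylpent-3-en-1-yl]-1,5,6-trimethyl-1,2,3,5,6,7,8,8a-octahydronaphthalene-1-carbaldehyde
Conditions: (S)-o-tolyl-CBS oxazaborolidine·Tf2NH (20 mol%), 12 (5 equiv), CH2Cl2, −78 to −40 °C
Reagents that add atoms: 12 methacrolein (CC(=C)C=O)
Why: Enantioselective Diels–Alder reaction under cationic oxazaborolidine (metal-free Lewis acid) catalysis in which the vinyl CH2 bonds to the enal β-carbon and ring carbon C5 to the α-carbon ("ortho" regiochemistry), the catalyst exposes only the Re face of the enal α-carbon (setting 4S), and the formyl-endo transition state then requires bonding to the C5 face syn to the two ring methyls (setting 5R), so both new centres are reagent-controlled against the small bias of the pseudo-symmetric C9 centre.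

**Step 7**
Reactants: 13 aldehyde (name as above)
Product: 14 (1S,5R,6S,8aR)-5-[(3E)-5-(acetyloxy)-3-methylpent-3-en-1-yl]-1,5,6-trimethyl-1,2,3,5,6,7,8,8a-octahydronaphthalene-1-carboxylic acid (target)
Conditions: NaClO2, NaH2PO4, 2-methylbut-2-ene (excess), t-BuOH/H2O, 0 °C to rt
Reagents that add atoms: sodium chlorite, NaClO2 ([Na+].[O-]Cl=O)
Why: Pinnick oxidation converts the α-quaternary (non-epimerisable) aldehyde to the acid, and 2-methylbut-2-ene scavenges HOCl so that both trisubstituted alkenes and the allylic acetate survive.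

**Compound list**
1 | 2,3-dimethylcyclohex-2-en-1-one | CC1=C(C)C(=O)CCC1 | starting material
2 | methyl vinyl ketone (but-3-en-2-one) | CC(=O)C=C | starting material
3 | (3S)-2,3-dimethylcyclohexan-1-one (C2 epimers, in equilibrium with its catalyst-bound imine/enamine) | CC1C(=O)CCC[C@@H]1C | intermediate
4 | (2R,3S)-2,3-dimethyl-2-(3-oxobutyl)cyclohexan-1-one | CC(=O)CC[C@@]1(C)C(=O)CCC[C@@H]1C | intermediate
5 | ethyl 2-[di(propan-2-yloxy)phosphoryl]acetate | CCOC(=O)CP(=O)(OC(C)C)OC(C)C | starting material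
6 | ethyl (2E)-5-[(1R,2S)-1,2-dimethyl-6-oxocyclohexyl]-3-methylpent-2-enoate | CCOC(=O)/C=C(\C)CC[C@@]1(C)C(=O)CCC[C@@H]1C | intermediate
7 | ethyl (2E)-5-[(1R,6S)-1,6-dimethyl-2-{[(trifluoromethyl)sulfonyl]oxy}cyclohex-2-en-1-yl]-3-methylpent-2-enoate | CCOC(=O)/C=C(\C)CC[C@@]1(C)C(OS(=O)(=O)C(F)(F)F)=CCC[C@@H]1C | intermediate
8 | tributyl(ethenyl)stannane | CCCC[Sn](CCCC)(CCCC)C=C | starting material
9 | ethyl (2E)-5-[(1R,6S)-2-ethenyl-1,6-dimethylcyclohex-2-en-1-yl]-3-methylpent-2-enoate | CCOC(=O)/C=C(\C)CC[C@@]1(C)C(C=C)=CCC[C@@H]1C | intermediate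
10 | (2E)-5-[(1R,6S)-2-ethenyl-1,6-dimethylcyclohex-2-en-1-yl]-3-methylpent-2-en-1-ol | OC/C=C(\C)CC[C@@]1(C)C(C=C)=CCC[C@@H]1C | intermediate
11 | (2E)-5-[(1R,6S)-2-ethenyl-1,6-dimethylcyclohex-2-en-1-yl]-3-methylpent-2-en-1-yl acetate | CC(=O)OC/C=C(\C)CC[C@@]1(C)C(C=C)=CCC[C@@H]1C | intermediate
12 | methacrolein (2-methylprop-2-enal) | CC(=C)C=O | starting material
13 | (1S,5R,6S,8aR)-5-[(3E)-5-(acetyloxy)-3-methylpent-3-en-1-yl]-1,5,6-trimethyl-1,2,3,5,6,7,8,8a-octahydronaphthalene-1-carbaldehyde | CC(=O)OC/C=C(\C)CC[C@@]1(C)C2=CCC[C@](C)(C=O)[C@@H]2CC[C@@H]1C | intermediate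
14 | (1S,5R,6S,8aR)-5-[(3E)-5-(acetyloxy)-3-methylpent-3-en-1-yl]-1,5,6-trimethyl-1,2,3,5,6,7,8,8a-octahydronaphthalene-1-carboxylic acid | CC(=O)OC/C=C(\C)CC[C@@]1(C)C2=CCC[C@](C)(C(=O)O)[C@@H]2CC[C@@H]1C | target

**Totals**
Total steps: 7. Longest linear sequence: 7 steps (1 → 4 → 6 → 7 → 9 → 11 → 13 → 14).

**Steps most likely to fail, with fallbacks**

Step 1 (the proposed new step). The hydride transfer to a tetrasubstituted enone may be slow or poorly selective, and the amine may be consumed by 2 before the hindered quaternary centre forms. The fallback is known chemistry; it sets out from 2 and comes back at 4. Purchased 2-methylcyclohex-2-en-1-one F1 takes the place of 1 and undergoes copper-catalysed asymmetric conjugate addition of AlMe3 (Cu(OTf)2 2 mol%, chiral phosphoramidite ligand, Et2O, −30 °C) with in situ O-silylation by Me3SiOTf to give the silyl enol ether trimethyl{[(3S)-2,3-dimethylcyclohex-1-en-1-yl]oxy}silane F2. A Mukaiyama–Michael addition of F2 to 2 (TiCl4, CH2Cl2, −78 °C), anti to the C3 methyl, then gives 4.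

Step 6. Three things can go wrong. The catalyst must make the dienophile bond to the diene face that carries the two ring methyls, which is probably the mismatched sense. The endo/exo preference of an α-methyl enal may be modest. The hindered diene may give some of the other regioisomer or oligomerise. The fallback replaces the intermolecular cycloaddition by a stereospecific lactone-enolate Claisen ring contraction; it sets out from 7 and comes back at 14. Reduction of 7 with i-Bu2AlH (−78 °C) gives allylic alcohol F6. Hydroboration of methyl 2-methylbut-3-enoate with 9-BBN-H gives alkylborane F7, and carbonylative Suzuki–Miyaura coupling of F6 with F7 (PdCl2(dppf), K3PO4, CO 1 atm, THF/DMF) gives enone keto ester F8. Reduction with (S)-Me-CBS/catecholborane (−78 °C) sets the C1 carbinol as the (R)-alcohol F9. Warming F9 with pyridinium p-toluenesulfonate in toluene closes δ-lactone F10. Treatment with LiN(i-Pr)2 (2.2 equiv) and Me3SiCl/Et3N (THF, −78 °C) gives bis-silyl ketene acetal F11. On heating in toluene, F11 rearranges through the enforced boat transition state, so the C1 configuration fixes 4S and 5R, and gives silyl ester F12. Dilute HCl work-up hydrolyses F12 to hydroxy acid F13, and acetylation (Ac2O, pyridine, DMAP; aqueous work-up cleaves the mixed anhydride) gives 14.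

Step 2. The 1,5-diketone can undergo base-induced intramolecular aldol (Robinson-type) cyclisation, chemoselectivity between the two ketones may be incomplete, and the E/Z ratio may be lower than hoped. The fallback separates the two carbonyls by protection; it sets out from 4 and comes back at 7. Selective ketalisation of the methyl ketone (1,2-bis(trimethylsilyloxy)ethane, Me3SiOTf cat., CH2Cl2, −78 °C) gives dioxolane F3. With no ester present, KN(SiMe3)2/PhNTf2 (THF, −78 °C) gives ketal enol triflate F4. Mild acid (pyridinium p-toluenesulfonate, wet acetone) unmasks keto enol triflate F5, whose only ketone undergoes the same olefination with 5/NaH to give 7.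

**Further compounds**
F1 | step 1 | 2-methylcyclohex-2-en-1-one (purchased) | CC1=CCCCC1=O
F2 | step 1 | trimethyl{[(3S)-2,3-dimethylcyclohex-1-en-1-yl]oxy}silane | CC1=C(O[Si](C)(C)C)CCC[C@@H]1C
F3 | step 2 | (2R,3S)-2,3-dimethyl-2-[2-(2-methyl-1,3-dioxolan-2-yl)ethyl]cyclohexan-1-one | CC1(CC[C@@]2(C)C(=O)CCC[C@@H]2C)OCCO1
F4 | step 2 | (5S,6R)-5,6-dimethyl-6-[2-(2-methyl-1,3-dioxolan-2-yl)ethyl]cyclohex-1-en-1-yl trifluoromethanesulfonate | CC1(CC[C@@]2(C)C(OS(=O)(=O)C(F)(F)F)=CCC[C@@H]2C)OCCO1
F5 | step 2 | (5S,6R)-5,6-dimethyl-6-(3-oxobutyl)cyclohex-1-en-1-yl trifluoromethanesulfonate | CC(=O)CC[C@@]1(C)C(OS(=O)(=O)C(F)(F)F)=CCC[C@@H]1C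
F6 | step 6 | (5S,6R)-6-[(3E)-5-hydroxy-3-methylpent-3-en-1-yl]-5,6-dimethylcyclohex-1-en-1-yl trifluoromethanesulfonate | OC/C=C(\C)CC[C@@]1(C)C(OS(=O)(=O)C(F)(F)F)=CCC[C@@H]1C
F7 | step 6 | methyl 4-(9-borabicyclo[3.3.1]nonan-9-yl)-2-methylbutanoate | COC(=O)C(C)CCB1C2CCCC1CCC2
F8 | step 6 | methyl 5-{(5S,6R)-6-[(3E)-5-hydroxy-3-methylpent-3-en-1-yl]-5,6-dimethylcyclohex-1-en-1-yl}-2-methyl-5-oxopentanoate (C2 epimers) | OC/C=C(\C)CC[C@@]1(C)C(C(=O)CCC(C)C(=O)OC)=CCC[C@@H]1C
F9 | step 6 | methyl (5R)-5-hydroxy-5-{(5S,6R)-6-[(3E)-5-hydroxy-3-methylpent-3-en-1-yl]-5,6-dimethylcyclohex-1-en-1-yl}-2-methylpentanoate (C2 epimers) | OC/C=C(\C)CC[C@@]1(C)C([C@H](O)CCC(C)C(=O)OC)=CCC[C@@H]1C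
F10 | step 6 | (6R)-6-{(5S,6R)-6-[(3E)-5-hydroxy-3-methylpent-3-en-1-yl]-5,6-dimethylcyclohex-1-en-1-yl}-3-methyloxan-2-one (C3 epimers) | OC/C=C(\C)CC[C@@]1(C)C([C@H]2CCC(C)C(=O)O2)=CCC[C@@H]1C
F11 | step 6 | O-trimethylsilyl ketene acetal of F10 with the side-chain hydroxyl as its trimethylsilyl ether | C[Si](C)(C)OC/C=C(\C)CC[C@@]1(C)C([C@H]2CCC(C)=C(O[Si](C)(C)C)O2)=CCC[C@@H]1C
F12 | step 6 | trimethylsilyl (1S,5R,6S,8aR)-1,5,6-trimethyl-5-{(3E)-3-methyl-5-[(trimethylsilyl)oxy]pent-3-en-1-yl}-1,2,3,5,6,7,8,8a-octahydronaphthalene-1-carboxylate | C[Si](C)(C)OC/C=C(\C)CC[C@@]1(C)C2=CCC[C@](C)(C(=O)O[Si](C)(C)C)[C@@H]2CC[C@@H]1C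
F13 | step 6 | (1S,5R,6S,8aR)-5-[(3E)-5-hydroxy-3-methylpent-3-en-1-yl]-1,5,6-trimethyl-1,2,3,5,6,7,8,8a-octahydronaphthalene-1-carboxylic acid | OC/C=C(\C)CC[C@@]1(C)C2=CCC[C@](C)(C(=O)O)[C@@H]2CC[C@@H]1C
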